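A direct plan would grow the tetramer ring by ring from 2,4,6-tris(benzyloxy)phenol A1 by copper-catalysed Ullmann etherification with 2,4-bis(benzyloxy)-6-bromo-3-(methoxymethoxy)benzaldehyde A2 for ring B and then twice with 4-bromo-2,6-bis(benzyloxy)benzaldehyde A3 for rings C and D, each coupling followed by Baeyer–Villiger oxidation of the formyl group to the next phenol, and would end with hydrogenolysis of the decabenzyl ether A4.
Its weakest steps would be, first, the three aryl ether couplings of di-ortho-alkoxy phenols: the same hindered bond formation would recur on ever more precious material, the last time on a tricyclic phenol near the end of a long linear sequence.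
Second, the formyl-to-hydroxyl oxidations after every coupling: the formyl group would be carried only to activate a bromide and then be cut out with peracid on increasingly electron-rich polyethers, so each ether bond would cost two or three steps with no gain in complexity.
Third, the preparation of the pentaoxygenated bromide A2 by lithiation and formylation next to bromine: many steps and a benzyne hazard would be spent on a ring that afterwards only serves as a coupling partner.
The target has no stereocentre and no ring to close, so nothing would be left to chance there; the price would be length, linearity and late risk.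

Plan of the new route
No aryl–oxygen bond is made by coupling: each ether oxygen is alkylated while it is a simple phenol, and the neighbouring ring is then built around the new O–C bond.
Ring C (C1 bears the ring B oxygen, C4 the ring D oxygen) is cut at C2–C3 and C5–C6 into a 3-aryloxyglutaconate on ring B and an aryloxymalonate on ring D; ring A is cut likewise at C2–C3 and C5–C6 into an aryloxymalonate on ring B and a 3-oxopentanedioate.
The enabling feature: in rings A and C the oxygens stand on alternate carbons (the 1,3,5-pattern of a folded tri-β-carbonyl chain). The ether carbon flanked by two hydroxyl-bearing carbons (C1 of ring A, C4 of ring C) is the central carbon of a malonate, and C1 of ring C is the keto carbon of a 3-oxopentanedioate used as its aryl enol ether.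
Order of rings: B (from acetophenone 1, its fourth oxygen by Elbs oxidation and its fifth by Baeyer–Villiger oxidation of the acetyl group) and D (from aldehyde 18) come from the aromatic pool; ring A is built on ring B in step 7; ring C is built last, between rings B and D, in step 14.
No hindered coupling, no formyl handle on the chain and no late peracid remain; the benzyl ester groups left on rings A and C by the annulations depart with the benzyl ethers in the final hydrogenolysis.

Key step: step 14

Assumption: the target is achiral; enol ether 17 is expected as a mixture of double-bond isomers and allene 16 as a racemate, and both elements disappear on aromatisation, so no stereodescriptor is given.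

Step 1
Reactants: 1 1-(2,4,6-trihydroxyphenyl)ethan-1-one
Product: 2 1-[2,4-bis(benzyloxy)-6-hydroxyphenyl]ethan-1-one
Conditions: BnBr (2.1 equiv), K2CO3, acetone, reflux
Reagents that add atoms: benzyl bromide BrCc1ccccc1
Why: Williamson etherification of the two non-chelated phenols; the hydroxyl hydrogen-bonded to the acetyl group is the least nucleophilic and stays free.

Step 2
Reactants: 2 1-[2,4-bis(benzyloxy)-6-hydroxyphenyl]ethan-1-one
Product: 4 1-[2,4-bis(benzyloxy)-3,6-dihydroxyphenyl]ethan-1-one, via aryl sulfate 3 (not isolated)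
Conditions: K2S2O8 (1.1 equiv), 10% aq. NaOH, pyridine, 15–20 °C; then HCl to pH 1, 90 °C, N2
Reagents that add atoms: potassium peroxodisulfate [K+].[K+].[O-]S(=O)(=O)OOS(=O)(=O)[O-]
Why: Elbs persulfate oxidation: the phenolate attacks a peroxide oxygen through its para carbon (C3, between the two benzyloxy groups) and acid hydrolyses the aryl sulfate, which places the fourth oxygen of ring B para to the one free hydroxyl, as in the classical oxidation of 2-hydroxy-4,6-dimethoxyacetophenone.

Step 3
Reactants: 4 1-[2,4-bis(benzyloxy)-3,6-dihydroxyphenyl]ethan-1-one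
Product: 5 1-[2,4-bis(benzyloxy)-6-hydroxy-3-(methoxymethoxy)phenyl]ethan-1-one
Conditions: MOMCl (1.1 equiv), i-Pr2NEt, CH2Cl2, 0 °C, Ar
Reagents that add atoms: chloromethyl methyl ether COCCl
Why: O-alkylation to the acetal occurs only at the non-chelated hydroxyl, since the hydroxyl hydrogen-bonded to the ketone does not react under amine base; this marks the future ring C oxygen and leaves the future ring A oxygen free.

Step 4
Reactants: 6 dibenzyl propanedioate
Product: 7 dibenzyl 2-chloropropanedioate
Conditions: SO2Cl2 (1.05 equiv), CH2Cl2, 0 °C → rt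
Reagents that add atoms: sulfuryl chloride O=S(=O)(Cl)Cl
Why: Electrophilic α-chlorination of the malonate enol, the standard preparation of chloromalonates, stops at the monochloride with one equivalent.

Step 5
Reactants: 5 1-[2,4-bis(benzyloxy)-6-hydroxy-3-(methoxymethoxy)phenyl]ethan-1-one; 7 dibenzyl 2-chloropropanedioate
Product: 8 dibenzyl 2-[2-acetyl-3,5-bis(benzyloxy)-4-(methoxymethoxy)phenoxy]propanedioate
Conditions: K2CO3, DMF, 40 °C
Reagents that add atoms: none
Why: Williamson ether synthesis by SN2 displacement of chloride from the doubly activated carbon fixes the ring A–O–ring B oxygen on an sp3 carbon; the di-ortho-substituted, electron-rich aryl ketone resists the intramolecular aldol reaction that simple salicyl carbonyl compounds undergo.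

Step 6
Reactants: 8 dibenzyl 2-[2-acetyl-3,5-bis(benzyloxy)-4-(methoxymethoxy)phenoxy]propanedioate
Product: 10 dibenzyl 2-[3,5-bis(benzyloxy)-2-hydroxy-4-(methoxymethoxy)phenoxy]propanedioate, via aryl acetate 9 (not isolated)
Conditions: mCPBA (2 equiv), CH2Cl2, rt; then K2CO3 (cat.), BnOH/THF, 0 °C → rt
Reagents that add atoms: mCPBA OOC(=O)c1cccc(Cl)c1
Why: Baeyer–Villiger oxidation with migration of the electron-rich trioxygenated aryl group turns the acetyl group into the hydroxyl next to the ether oxygen, and the acetate is removed with benzyl alcohol so that the benzyl esters cannot be scrambled.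

Step 7
Reactants: 10 dibenzyl 2-[3,5-bis(benzyloxy)-2-hydroxy-4-(methoxymethoxy)phenoxy]propanedioate; 11 dibenzyl 3-oxopentanedioate
Product: 13 dibenzyl 5-[3,5-bis(benzyloxy)-2-hydroxy-4-(methoxymethoxy)phenoxy]-2,4,6-trihydroxybenzene-1,3-dicarboxylate, via acyclic diketo triester 12 (not isolated)
Conditions: NaH (2.2 equiv), 11 (1.5 equiv), THF, 0 °C; then toluene, 90 °C; 1 M HCl work-up
Reagents that add atoms: none
Why: Claisen condensation of the sodium enolate of 11 with one ester of 10 and Dieckmann closure (6-exo-trig) of the second active methylene onto the other ester, the malonate–oxopentanedioate synthesis of phloroglucinols, builds ring A around the ether carbon; aromatisation to the phenoxide drives the equilibria, attack in either sense gives the same arene, and the ring B hydroxyl is a spectator phenoxide.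

Step 8
Reactants: 13 dibenzyl 5-[3,5-bis(benzyloxy)-2-hydroxy-4-(methoxymethoxy)phenoxy]-2,4,6-trihydroxybenzene-1,3-dicarboxylate
Product: 14 dibenzyl 2,4,6-tris(benzyloxy)-5-[2,3,5-tris(benzyloxy)-4-(methoxymethoxy)phenoxy]benzene-1,3-dicarboxylate
Conditions: BnBr (6 equiv), Cs2CO3, DMF, 60 °C
Reagents that add atoms: benzyl bromide BrCc1ccccc1
Why: Williamson etherification of all four phenols (forcing conditions for the ester-chelated ones) leaves the acetal-protected oxygen as the only one that can later be addressed; no acidic C–H remains to compete.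

Step 9
Reactants: 14 dibenzyl 2,4,6-tris(benzyloxy)-5-[2,3,5-tris(benzyloxy)-4-(methoxymethoxy)phenoxy]benzene-1,3-dicarboxylate
Product: 15 dibenzyl 2,4,6-tris(benzyloxy)-5-[2,3,5-tris(benzyloxy)-4-hydroxyphenoxy]benzene-1,3-dicarboxylate
Conditions: conc. HCl (cat.), MeOH/THF, 45 °C
Reagents that add atoms: none
Why: Acid-catalysed acetal exchange removes the methoxymethyl group alone and frees the di-ortho-benzyloxy hydroxyl of ring B; the hindered benzoates, benzyl ethers and the diaryl ether are inert.

Step 10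
Reactants: 11 dibenzyl 3-oxopentanedioate
Product: 16 dibenzyl penta-2,3-dienedioate (racemic)
Conditions: 2-chloro-1,3-dimethylimidazolinium chloride, Et3N, CH2Cl2, 0 °C
Reagents that add atoms: none
Why: Dehydration of the enol of the β-keto diester through its O-amidinium ether and 1,2-elimination is a known preparation of allene-1,3-dicarboxylates.

Step 11
Reactants: 15 dibenzyl 2,4,6-tris(benzyloxy)-5-[2,3,5-tris(benzyloxy)-4-hydroxyphenoxy]benzene-1,3-dicarboxylate; 16 dibenzyl penta-2,3-dienedioate
Product: 17 dibenzyl 3-{2,3,6-tris(benzyloxy)-4-[2,4,6-tris(benzyloxy)-3,5-bis(benzyloxycarbonyl)phenoxy]phenoxy}pent-2-enedioate (mixture of double-bond isomers)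
Conditions: Et3N (0.2 equiv), 16 (1.3 equiv), MeCN, 0 °C → rt
Reagents that add atoms: none
Why: Base-catalysed oxa-Michael addition of the phenol to the central allene carbon, a known route to 3-aryloxyglutaconates, makes the ring B–O–ring C bond at an sp carbon that a di-ortho-substituted phenoxide reaches without strain; the double-bond geometry is irrelevant.

Step 12
Reactants: 18 3,4,5-tris(benzyloxy)benzaldehyde
Product: 20 3,4,5-tris(benzyloxy)phenol, via aryl formate 19 (not isolated)
Conditions: mCPBA, CH2Cl2, rt; then K2CO3 (cat.), MeOH, rt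
Reagents that add atoms: mCPBA OOC(=O)c1cccc(Cl)c1
Why: Baeyer–Villiger oxidation of the aldehyde with migration of the para-alkoxyaryl group and methanolysis of the formate gives the ring D phenol.

Step 13
Reactants: 20 3,4,5-tris(benzyloxy)phenol; 7 dibenzyl 2-chloropropanedioate
Product: 21 dibenzyl 2-[3,4,5-tris(benzyloxy)phenoxy]propanedioate
Conditions: 7 (1.2 equiv), K2CO3, acetone, 50 °C
Reagents that add atoms: none
Why: Williamson ether synthesis at the activated chloromalonate carbon by an unhindered phenoxide sets the ring C–O–ring D oxygen on an sp3 carbon.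

Step 14
Reactants: 17 dibenzyl 3-{2,3,6-tris(benzyloxy)-4-[2,4,6-tris(benzyloxy)-3,5-bis(benzyloxycarbonyl)phenoxy]phenoxy}pent-2-enedioate; 21 dibenzyl 2-[3,4,5-tris(benzyloxy)phenoxy]propanedioate
Product: 23 dibenzyl 4,6-dihydroxy-5-[3,4,5-tris(benzyloxy)phenoxy]-2-{2,3,6-tris(benzyloxy)-4-[2,4,6-tris(benzyloxy)-3,5-bis(benzyloxycarbonyl)phenoxy]phenoxy}benzene-1,3-dicarboxylate, via acyclic keto triester 22 (not isolated)
Conditions: NaH (1.1 equiv), THF, 0 °C; 21 (1.5 equiv); 65 °C, Ar; 1 M HCl work-up
Reagents that add atoms: none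
Why: Proposed new method: deprotonation of 17 gives a symmetrical pentadienyl anion (a vinylogous malonate) whose terminus is C-acylated by one ester of 21 (Claisen condensation) to give 22; the other terminus then closes onto the remaining ester of the malonate unit (Dieckmann condensation, 6-exo-trig through the ester enolate) and the cyclohexadienone tautomerises to the resorcinol dianion, which makes every earlier equilibrium irreversible. The closest known reaction type is the condensation of malonic esters with 3-oxopentanedioates to phloroglucinol dicarboxylates (step 7); here the keto carbon is replaced by its aryl enol ether, so this carbon enters the new ring already bearing the oxygen of ring B. Ring C is the only ring formed, it arises from open-chain carbons of both partners, and no stereocentre is created. The selectivity needed is C- over O-acylation and cross- over self-condensation: the esters of 17 are vinylogous carbonates or di-ortho-substituted benzoates that its own anion cannot attack productively, the carbanion of 21 is tertiary so that its self-acylation cannot be locked by deprotonation and reverts, and any enol lactone formed by O-attack is reopened by benzyl oxide whereas aromatisation is not reversed. Attack at either terminus of the anion gives the same arene, so no regiochemical question arises, and the two benzyl oxide ions released are consumed by the acidic product.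

Step 15
Reactants: 23 dibenzyl 4,6-dihydroxy-5-[3,4,5-tris(benzyloxy)phenoxy]-2-{2,3,6-tris(benzyloxy)-4-[2,4,6-tris(benzyloxy)-3,5-bis(benzyloxycarbonyl)phenoxy]phenoxy}benzene-1,3-dicarboxylate
Product: 25 5-{2,6-dihydroxy-4-[2,3,6-trihydroxy-4-(2,4,6-trihydroxyphenoxy)phenoxy]phenoxy}benzene-1,2,3-triol (CNP0018315.0), via tetracarboxylic acid 24 (not isolated)
Conditions: H2 (1 atm), 10% Pd/C, THF/MeOH, rt; filtration under Ar; then degassed H2O/THF, 80 °C, Ar; concentration under Ar
Reagents that add atoms: none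
Why: Catalytic hydrogenolysis cleaves the nine benzyl ethers and four benzyl esters, and the resulting 2,4,6-trioxygenated benzoic acids lose carbon dioxide on gentle heating by ipso-protonation, so the carboxyl groups that enabled both annulations vanish without base or oxidant.

Compound list
1 | 1-(2,4,6-trihydroxyphenyl)ethan-1-one | CC(=O)c1c(O)cc(O)cc1O | starting material
2 | 1-[2,4-bis(benzyloxy)-6-hydroxyphenyl]ethan-1-one | CC(=O)c1c(O)cc(OCc2ccccc2)cc1OCc1ccccc1 | intermediate
3 | potassium 3-acetyl-2,6-bis(benzyloxy)-4-hydroxyphenyl sulfate | CC(=O)c1c(O)cc(OCc2ccccc2)c(OS(=O)(=O)[O-])c1OCc1ccccc1.[K+] | intermediate (not isolated)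
4 | 1-[2,4-bis(benzyloxy)-3,6-dihydroxyphenyl]ethan-1-one | CC(=O)c1c(O)cc(OCc2ccccc2)c(O)c1OCc1ccccc1 | intermediate
5 | 1-[2,4-bis(benzyloxy)-6-hydroxy-3-(methoxymethoxy)phenyl]ethan-1-one | CC(=O)c1c(O)cc(OCc2ccccc2)c(OCOC)c1OCc1ccccc1 | intermediate
6 | dibenzyl propanedioate (dibenzyl malonate) | O=C(CC(=O)OCc1ccccc1)OCc1ccccc1 | starting material
7 | dibenzyl 2-chloropropanedioate | O=C(OCc1ccccc1)C(Cl)C(=O)OCc1ccccc1 | intermediate
8 | dibenzyl 2-[2-acetyl-3,5-bis(benzyloxy)-4-(methoxymethoxy)phenoxy]propanedioate | CC(=O)c1c(OC(C(=O)OCc2ccccc2)C(=O)OCc2ccccc2)cc(OCc2ccccc2)c(OCOC)c1OCc1ccccc1 | intermediate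
9 | dibenzyl 2-[2-(acetyloxy)-3,5-bis(benzyloxy)-4-(methoxymethoxy)phenoxy]propanedioate | CC(=O)Oc1c(OC(C(=O)OCc2ccccc2)C(=O)OCc2ccccc2)cc(OCc2ccccc2)c(OCOC)c1OCc1ccccc1 | intermediate (not isolated)
10 | dibenzyl 2-[3,5-bis(benzyloxy)-2-hydroxy-4-(methoxymethoxy)phenoxy]propanedioate | Oc1c(OC(C(=O)OCc2ccccc2)C(=O)OCc2ccccc2)cc(OCc2ccccc2)c(OCOC)c1OCc1ccccc1 | intermediate
11 | dibenzyl 3-oxopentanedioate | O=C(CC(=O)OCc1ccccc1)CC(=O)OCc1ccccc1 | starting material
12 | tribenzyl 1-[3,5-bis(benzyloxy)-2-hydroxy-4-(methoxymethoxy)phenoxy]-2,4-dioxopentane-1,3,5-tricarboxylate | O=C(OCc1ccccc1)CC(=O)C(C(=O)OCc1ccccc1)C(=O)C(Oc1cc(OCc2ccccc2)c(OCOC)c(OCc2ccccc2)c1O)C(=O)OCc1ccccc1 | intermediate (not isolated)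
13 | dibenzyl 5-[3,5-bis(benzyloxy)-2-hydroxy-4-(methoxymethoxy)phenoxy]-2,4,6-trihydroxybenzene-1,3-dicarboxylate | O=C(OCc1ccccc1)c1c(O)c(C(=O)OCc2ccccc2)c(O)c(Oc2cc(OCc3ccccc3)c(OCOC)c(OCc3ccccc3)c2O)c1O | intermediate
14 | dibenzyl 2,4,6-tris(benzyloxy)-5-[2,3,5-tris(benzyloxy)-4-(methoxymethoxy)phenoxy]benzene-1,3-dicarboxylate | O=C(OCc1ccccc1)c1c(OCc2ccccc2)c(C(=O)OCc2ccccc2)c(OCc2ccccc2)c(Oc2cc(OCc3ccccc3)c(OCOC)c(OCc3ccccc3)c2OCc2ccccc2)c1OCc1ccccc1 | intermediate
15 | dibenzyl 2,4,6-tris(benzyloxy)-5-[2,3,5-tris(benzyloxy)-4-hydroxyphenoxy]benzene-1,3-dicarboxylate | O=C(OCc1ccccc1)c1c(OCc2ccccc2)c(C(=O)OCc2ccccc2)c(OCc2ccccc2)c(Oc2cc(OCc3ccccc3)c(O)c(OCc3ccccc3)c2OCc2ccccc2)c1OCc1ccccc1 | intermediate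
16 | dibenzyl penta-2,3-dienedioate (racemic) | O=C(OCc1ccccc1)C=C=CC(=O)OCc1ccccc1 | intermediate
17 | dibenzyl 3-{2,3,6-tris(benzyloxy)-4-[2,4,6-tris(benzyloxy)-3,5-bis(benzyloxycarbonyl)phenoxy]phenoxy}pent-2-enedioate (mixture of double-bond isomers) | O=C(OCc1ccccc1)C=C(CC(=O)OCc1ccccc1)Oc1c(OCc2ccccc2)cc(Oc2c(OCc3ccccc3)c(C(=O)OCc3ccccc3)c(OCc3ccccc3)c(C(=O)OCc3ccccc3)c2OCc2ccccc2)c(OCc2ccccc2)c1OCc1ccccc1 | intermediate
18 | 3,4,5-tris(benzyloxy)benzaldehyde | O=Cc1cc(OCc2ccccc2)c(OCc2ccccc2)c(OCc2ccccc2)c1 | starting material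
19 | 3,4,5-tris(benzyloxy)phenyl formate | O=COc1cc(OCc2ccccc2)c(OCc2ccccc2)c(OCc2ccccc2)c1 | intermediate (not isolated)
20 | 3,4,5-tris(benzyloxy)phenol | Oc1cc(OCc2ccccc2)c(OCc2ccccc2)c(OCc2ccccc2)c1 | intermediate
21 | dibenzyl 2-[3,4,5-tris(benzyloxy)phenoxy]propanedioate | O=C(OCc1ccccc1)C(Oc1cc(OCc2ccccc2)c(OCc2ccccc2)c(OCc2ccccc2)c1)C(=O)OCc1ccccc1 | intermediate
22 | tribenzyl 2-oxo-4-{2,3,6-tris(benzyloxy)-4-[2,4,6-tris(benzyloxy)-3,5-bis(benzyloxycarbonyl)phenoxy]phenoxy}-1-[3,4,5-tris(benzyloxy)phenoxy]pent-4-ene-1,3,5-tricarboxylate | O=C(OCc1ccccc1)C=C(Oc1c(OCc2ccccc2)cc(Oc2c(OCc3ccccc3)c(C(=O)OCc3ccccc3)c(OCc3ccccc3)c(C(=O)OCc3ccccc3)c2OCc2ccccc2)c(OCc2ccccc2)c1OCc1ccccc1)C(C(=O)OCc1ccccc1)C(=O)C(Oc1cc(OCc2ccccc2)c(OCc2ccccc2)c(OCc2ccccc2)c1)C(=O)OCc1ccccc1 | intermediate (not isolated)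
23 | dibenzyl 4,6-dihydroxy-5-[3,4,5-tris(benzyloxy)phenoxy]-2-{2,3,6-tris(benzyloxy)-4-[2,4,6-tris(benzyloxy)-3,5-bis(benzyloxycarbonyl)phenoxy]phenoxy}benzene-1,3-dicarboxylate | O=C(OCc1ccccc1)c1c(O)c(Oc2cc(OCc3ccccc3)c(OCc3ccccc3)c(OCc3ccccc3)c2)c(O)c(C(=O)OCc2ccccc2)c1Oc1c(OCc2ccccc2)cc(Oc2c(OCc3ccccc3)c(C(=O)OCc3ccccc3)c(OCc3ccccc3)c(C(=O)OCc3ccccc3)c2OCc2ccccc2)c(OCc2ccccc2)c1OCc1ccccc1 | intermediate
24 | 2-[4-(3,5-dicarboxy-2,4,6-trihydroxyphenoxy)-2,3,6-trihydroxyphenoxy]-4,6-dihydroxy-5-(3,4,5-trihydroxyphenoxy)benzene-1,3-dicarboxylic acid | OC(=O)c1c(O)c(Oc2cc(O)c(O)c(O)c2)c(O)c(C(=O)O)c1Oc1c(O)cc(Oc2c(O)c(C(=O)O)c(O)c(C(=O)O)c2O)c(O)c1O | intermediate (not isolated)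
25 | 5-{2,6-dihydroxy-4-[2,3,6-trihydroxy-4-(2,4,6-trihydroxyphenoxy)phenoxy]phenoxy}benzene-1,2,3-triol (CNP0018315.0) | Oc1cc(O)c(Oc2cc(O)c(Oc3cc(O)c(Oc4cc(O)c(O)c(O)c4)c(O)c3)c(O)c2O)c(O)c1 | target

Total step count: 15. Longest linear sequence: 11 steps (1, 2, 3, 5, 6, 7, 8, 9, 11, 14, 15); steps 4, 10, 12 and 13 are side branches.

Steps most likely to fail

Step 14. The anion of 17 may be acylated too slowly by the partly deprotonated malonate 21. At the temperature then needed, benzyl oxide could exchange the ring B aryloxy group at the enol ether carbon by elimination to the allene and re-addition, or the sequence could stall at an enol lactone. The fallback uses known chemistry and takes rings C and D from the aromatic pool; it sets out from 15 and comes back to the route at 25. 4-Bromo-2,6-bis(benzyloxy)benzaldehyde A3 would be oxidised with mCPBA to 4-bromo-2,6-bis(benzyloxy)phenyl formate F1 and methanolysed (K2CO3, MeOH) to 4-bromo-2,6-bis(benzyloxy)phenol F2. Ullmann etherification of F2 with 1,2,3-tris(benzyloxy)-5-iodobenzene F3 (CuI, picolinic acid, K3PO4, DMSO, 80 °C; the iodide reacts before the bromide) would give 1,3-bis(benzyloxy)-5-bromo-2-[3,4,5-tris(benzyloxy)phenoxy]benzene F4. Phenol 15 and F4 under the same copper catalysis at 100 °C would give dibenzyl 2,4,6-tris(benzyloxy)-5-[2,3,5-tris(benzyloxy)-4-{3,5-bis(benzyloxy)-4-[3,4,5-tris(benzyloxy)phenoxy]phenoxy}phenoxy]benzene-1,3-dicarboxylate F5, which would be hydrogenolysed and decarboxylated under the conditions of step 15 to 25.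

Step 7. Self-condensation of 11 may outrun acylation by the malonate of 10, which is largely deprotonated and therefore a poor electrophile. The fallback activates one ester through the neighbouring phenol and separates the two C–C bond formations; it sets out from 10 and comes back at 13. Lactonisation of 10 (K2CO3 cat., toluene, 90 °C, reduced pressure to remove benzyl alcohol) would give the aryl ester lactone benzyl 5,7-bis(benzyloxy)-6-(methoxymethoxy)-3-oxo-2,3-dihydro-1,4-benzodioxine-2-carboxylate F6. The magnesium enolate of 11 (MgCl2, Et3N, MeCN, 0 °C) would be C-acylated by this aryl ester with ring opening, which delivers the phenoxide of 12 at a temperature where 11 does not self-condense; DBU at 60 °C would then close ring A to 13.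

Step 2. Incomplete conversion and over-oxidation of the electron-rich phenolate by persulfate, the classical weakness of the Elbs reaction, may be aggravated by the low solubility of the dibenzyl ether in the aqueous base. The fallback replaces substitution at the para carbon by oxidation to the quinone and reduction; it sets out from 2 and comes back at 4. Oxidation of 2 with Fremy's salt, (KSO3)2NO, in acetone/aqueous KH2PO4 would give 2-acetyl-3,5-bis(benzyloxy)cyclohexa-2,5-diene-1,4-dione F7, and Na2S2O4 in EtOAc/H2O would reduce it to 4.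

Further compounds
F1 | step 14 | 4-bromo-2,6-bis(benzyloxy)phenyl formate | O=COc1c(OCc2ccccc2)cc(Br)cc1OCc1ccccc1
F2 | step 14 | 4-bromo-2,6-bis(benzyloxy)phenol | Oc1c(OCc2ccccc2)cc(Br)cc1OCc1ccccc1
F3 | step 14 | 1,2,3-tris(benzyloxy)-5-iodobenzene | Ic1cc(OCc2ccccc2)c(OCc2ccccc2)c(OCc2ccccc2)c1
F4 | step 14 | 1,3-bis(benzyloxy)-5-bromo-2-[3,4,5-tris(benzyloxy)phenoxy]benzene | Brc1cc(OCc2ccccc2)c(Oc2cc(OCc3ccccc3)c(OCc3ccccc3)c(OCc3ccccc3)c2)c(OCc2ccccc2)c1
F5 | step 14 | dibenzyl 2,4,6-tris(benzyloxy)-5-[2,3,5-tris(benzyloxy)-4-{3,5-bis(benzyloxy)-4-[3,4,5-tris(benzyloxy)phenoxy]phenoxy}phenoxy]benzene-1,3-dicarboxylate | O=C(OCc1ccccc1)c1c(OCc2ccccc2)c(C(=O)OCc2ccccc2)c(OCc2ccccc2)c(Oc2cc(OCc3ccccc3)c(Oc3cc(OCc4ccccc4)c(Oc4cc(OCc5ccccc5)c(OCc5ccccc5)c(OCc5ccccc5)c4)c(OCc4ccccc4)c3)c(OCc3ccccc3)c2OCc2ccccc2)c1OCc1ccccc1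
F6 | step 7 | benzyl 5,7-bis(benzyloxy)-6-(methoxymethoxy)-3-oxo-2,3-dihydro-1,4-benzodioxine-2-carboxylate | O=C(OCc1ccccc1)C1Oc2cc(OCc3ccccc3)c(OCOC)c(OCc3ccccc3)c2OC1=O
F7 | step 2 | 2-acetyl-3,5-bis(benzyloxy)cyclohexa-2,5-diene-1,4-dione | CC(=O)C1=C(OCc2ccccc2)C(=O)C(OCc2ccccc2)=CC1=O
A1 | direct plan | 2,4,6-tris(benzyloxy)phenol | Oc1c(OCc2ccccc2)cc(OCc2ccccc2)cc1OCc1ccccc1
A2 | direct plan | 2,4-bis(benzyloxy)-6-bromo-3-(methoxymethoxy)benzaldehyde | O=Cc1c(Br)cc(OCc2ccccc2)c(OCOC)c1OCc1ccccc1
A3 | direct plan | 4-bromo-2,6-bis(benzyloxy)benzaldehyde | O=Cc1c(OCc2ccccc2)cc(Br)cc1OCc1ccccc1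
A4 | direct plan | 2,6-bis(benzyloxy)-4-(2,6-bis(benzyloxy)-4-{2,3,6-tris(benzyloxy)-4-[2,4,6-tris(benzyloxy)phenoxy]phenoxy}phenoxy)phenol | Oc1c(OCc2ccccc2)cc(Oc2c(OCc3ccccc3)cc(Oc3c(OCc4ccccc4)cc(Oc4c(OCc5ccccc5)cc(OCc5ccccc5)cc4OCc4ccccc4)c(OCc4ccccc4)c3OCc3ccccc3)cc2OCc2ccccc2)cc1OCc1ccccc1
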